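**Retrosynthetic overview**
1. 9 ⇐ 8: anti (SN2-like) hydrolysis of a vinyl oxirane at its allylic carbon, giving C5–OH trans to C6–OH.
2. 8 ⇐ 7 ⇐ 6: hydroxyl-directed epoxidation of the dienyl dibenzoate syn to the tertiary OH (sets C6–O); 7 comes from 6 by benzoylation.
3. 6 ⇐ 5 ⇐ 2 + 4 (key step): enantioselective hydroxylative dearomatisation of phenol 2 by chiral iodane 4 sets the quaternary carbinol; quinol 5 is reduced in the same flask (sets C2).
4. 2 ⇐ salicyl alcohol 1; 4 ⇐ commercial diiodobinaphthyl 3.
5. Rings: the cyclohexene is the benzene ring of 1, dearomatised in step 3 and never built; the oxirane of 8 is the only ring formed (step 5) and is opened in step 6.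

Assumption: locants follow the name of 9 (C1 quaternary carbinol, C2 benzoyloxy, C3=C4, C5 and C6 hydroxy); the enantiomer of iodane 4 that gives the (R)-quinol 5 is used in step 3.

**Step 1**
Reactants: 1 2-(hydroxymethyl)phenol (salicyl alcohol)
Product: 2 (2-hydroxyphenyl)methyl benzoate
Conditions: vinyl benzoate (3 equiv), immobilised Candida antarctica lipase B (Novozym 435), MTBE, 45 °C
Reagents that add atoms: vinyl benzoate, C=COC(=O)c1ccccc1
Why: Lipase-catalysed transesterification with an enol ester, made irreversible by tautomerisation of the vinyl alcohol, acylates only the primary benzylic hydroxyl because the phenol is not accepted as nucleophile by the serine hydrolase, and the neutral medium avoids base-induced ortho-quinone methide formation; no stereocentre is formed.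

**Step 2** (reagent branch)
Reactants: 3 2,2'-diiodo-1,1'-binaphthalene
Product: 4 2,2'-diiodyl-1,1'-binaphthalene
Conditions: dimethyldioxirane (ca. 0.08 M in acetone, 6 equiv), CH2Cl2, 0 °C to rt; solid collected and dried
Reagents that add atoms: dimethyldioxirane, CC1(C)OO1
Why: Dioxirane oxygen-atom transfer (oxidation of an aryl iodide to an iodylarene) takes each iodine to the pentavalent state without touching the configurationally stable biaryl axis, which is the only stereo-element of the reagent.

**Step 3** (key step)
Reactants: 2 (2-hydroxyphenyl)methyl benzoate; 4 2,2'-diiodyl-1,1'-binaphthalene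
Product: 6 [(1R,6S)-1,6-dihydroxycyclohexa-2,4-dien-1-yl]methyl benzoate, via ortho-quinol 5 (not isolated)
Conditions: 4 (1.1 equiv) of the handedness that delivers the (R)-quinol, CH2Cl2–THF, 0.02 M, −40 °C; then CeCl3·7H2O, NaBH4, MeOH, −78 °C, added cold before any warming or work-up
Reagents that add atoms: 2,2'-diiodyl-1,1'-binaphthalene (compound 4, oxygen donor), O=I(=O)c1ccc2ccccc2c1-c1c(I(=O)=O)ccc2ccccc12
Why: Proposed new method: hydroxylative phenol dearomatisation — the phenol exchanges onto pentavalent iodine and oxygen is passed in a [2,3]-type shift to the substituted ortho carbon (the site that achiral IBX-type reagents are known to attack in this very phenol), here inside the C2-symmetric biaryl pocket so that one face of the arene is selected and the quaternary carbinol of 5 is set as (R), the closest known reactions being the racemic IBX/SIBX hydroxylative dearomatisation of 2-alkylphenols and its asymmetric variants with chiral biaryl iodanes; the quinol, which would otherwise undergo [4+2] dimerisation on warming, is trapped cold and dilute by a Luche 1,2-reduction in which hydride enters from the face of the small hydroxyl, anti to the CH2OBz arm, giving the trans-diol (new centre S).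

**Step 4**
Reactants: 6 [(1R,6S)-1,6-dihydroxycyclohexa-2,4-dien-1-yl]methyl benzoate
Product: 7 [(1R,6S)-6-(benzoyloxy)-1-hydroxycyclohexa-2,4-dien-1-yl]methyl benzoate
Conditions: BzCl (1.3 equiv), pyridine, 4-(dimethylamino)pyridine (5 mol%), CH2Cl2, 0 °C
Reagents that add atoms: benzoyl chloride, O=C(Cl)c1ccccc1
Why: Nucleophile-catalysed O-acylation with an acyl chloride reaches the secondary allylic hydroxyl while the tertiary one is inert, and since any benzoyl that wandered between the 1,3-related primary and secondary oxygens in step 3 ends in the same dibenzoate, no stereocentre or regiochemistry is at stake.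

**Step 5**
Reactants: 7 [(1R,6S)-6-(benzoyloxy)-1-hydroxycyclohexa-2,4-dien-1-yl]methyl benzoate
Product: 8 [(1S,2R,3S,6S)-3-(benzoyloxy)-2-hydroxy-7-oxabicyclo[4.1.0]hept-4-en-2-yl]methyl benzoate
Conditions: mCPBA (1.05 equiv), CH2Cl2 / aqueous phosphate buffer pH 8, 0 °C
Reagents that add atoms: mCPBA, O=C(OO)c1cccc(Cl)c1
Why: Henbest hydroxyl-directed Prilezhaev epoxidation: the tertiary allylic OH hydrogen-bonds the peracid and delivers oxygen to its own face of the adjacent C5=C6 bond (also the face anti to both benzoyloxy-bearing substituents), while the C3=C4 bond is deactivated by the allylic benzoate, so both oxirane carbons are set with the oxygen cis to the tertiary hydroxyl.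

**Step 6**
Reactants: 8 [(1S,2R,3S,6S)-3-(benzoyloxy)-2-hydroxy-7-oxabicyclo[4.1.0]hept-4-en-2-yl]methyl benzoate
Product: 9 [(1S,2S,5R,6S)-2-(benzoyloxy)-1,5,6-trihydroxycyclohex-3-en-1-yl]methyl benzoate
Conditions: HClO4 (5 mol%), THF–H2O 1:1, 0 °C
Reagents that add atoms: water, O
Why: Acid-catalysed, SN2-like anti opening of a vinyl oxirane by water occurs at the allylic carbon C5 (activated by the alkene, whereas C6 is neopentylic and the remote alkene terminus is deactivated by the adjacent benzoate), inverting C5 and retaining the C6–O bond, which gives the 5,6-trans diol with C6–OH cis to the tertiary hydroxyl, that is 9.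

**Compound list**
1 | 2-(hydroxymethyl)phenol (salicyl alcohol) | OCc1ccccc1O | starting material
2 | (2-hydroxyphenyl)methyl benzoate | O=C(OCc1ccccc1O)c1ccccc1 | intermediate
3 | 2,2'-diiodo-1,1'-binaphthalene (axial chirality, one enantiomer) | Ic1ccc2ccccc2c1-c1c(I)ccc2ccccc12 | starting material
4 | 2,2'-diiodyl-1,1'-binaphthalene (axial chirality, one enantiomer) | O=I(=O)c1ccc2ccccc2c1-c1c(I(=O)=O)ccc2ccccc12 | intermediate
5 | [(1R)-1-hydroxy-2-oxocyclohexa-3,5-dien-1-yl]methyl benzoate | O=C(OC[C@@]1(O)C(=O)C=CC=C1)c1ccccc1 | intermediate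
6 | [(1R,6S)-1,6-dihydroxycyclohexa-2,4-dien-1-yl]methyl benzoate | O=C(OC[C@@]1(O)[C@@H](O)C=CC=C1)c1ccccc1 | intermediate
7 | [(1R,6S)-6-(benzoyloxy)-1-hydroxycyclohexa-2,4-dien-1-yl]methyl benzoate | O=C(OC[C@@]1(O)[C@@H](OC(=O)c2ccccc2)C=CC=C1)c1ccccc1 | intermediate
8 | [(1S,2R,3S,6S)-3-(benzoyloxy)-2-hydroxy-7-oxabicyclo[4.1.0]hept-4-en-2-yl]methyl benzoate | O=C(OC[C@@]1(O)[C@@H](OC(=O)c2ccccc2)C=C[C@@H]2O[C@H]12)c1ccccc1 | intermediate
9 | [(1S,2S,5R,6S)-2-(benzoyloxy)-1,5,6-trihydroxycyclohex-3-en-1-yl]methyl benzoate | O=C(OC[C@@]1(O)[C@@H](OC(=O)c2ccccc2)C=C[C@@H](O)[C@@H]1O)c1ccccc1 | target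

The descriptor of the quaternary carbon changes from R (5–8) to S (9) only because the CIP ranking of its neighbours changes; no bond to it is touched after step 3.

**Step count and risks**
Total step count: 6 (five on the main line plus the one-step preparation of reagent 4). Longest linear sequence: 5 steps (1 → 2 → 6 → 7 → 8 → 9).

Most likely to fail, first: step 3. The enantioselectivity of the iodane on this particular phenol is unproven, and the reduction has to outrun the [4+2] dimerisation of quinol 5. The fallback sets out from 2 and comes back at 8. Phenol 2 is dearomatised with achiral stabilised 2-iodoxybenzoic acid (SIBX) in THF, the reagent already known to give the quinol from this phenol, which furnishes the racemic quinol F1. This is reduced in the same flask as in step 3 to the racemic trans-diol F2 and benzoylated as in step 4 to the racemic dibenzoate F3. The asymmetry is then introduced by kinetic resolution in the hydroxyl-directed epoxidation: Hf(OtBu)4 with (1R,2R)-N,N'-dihydroxy-N,N'-bis(diphenylacetyl)cyclohexane-1,2-diamine (or its antipode, whichever is matched) and cumene hydroperoxide in toluene epoxidises one enantiomer of F3 to 8, and the unreacted antipode is separated.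

Second: step 5. The peracid may attack the C3=C4 bond or the wrong face, or the vinyl oxirane may not survive isolation. The fallback sets out from 7 and comes back at 9 without any oxirane. Stoichiometric OsO4 with TMEDA in CH2Cl2 at −78 °C (hydrogen-bond-directed syn-dihydroxylation of the alkene next to the tertiary OH, osmate then cleaved with aqueous NaHSO3) gives the all-cis triol [(1S,2S,5S,6S)-2-(benzoyloxy)-1,5,6-trihydroxycyclohex-3-en-1-yl]methyl benzoate F4. MnO2 in CH2Cl2 oxidises only its allylic C5 hydroxyl to the enone [(1S,2S,6R)-2-(benzoyloxy)-1,6-dihydroxy-5-oxocyclohex-3-en-1-yl]methyl benzoate F5. Hydroxyl-delivered reduction with Me4NBH(OAc)3 in MeCN–AcOH at −30 °C then places the new C5 hydroxyl trans to the C6 hydroxyl, giving 9.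

Third: step 6. Water may add at the remote alkene terminus (1,4-opening), open with retention through an allyl cation, or a benzoate may participate. The fallback sets out from 8 and comes back at 9. The oxirane is opened under non-ionising conditions with chloroacetic acid and caesium chloroacetate in DMF at 40 °C (carboxylate SN2 at the allylic carbon) to the chloroacetate [(1S,2S,5R,6S)-2-(benzoyloxy)-5-(chloroacetoxy)-1,6-dihydroxycyclohex-3-en-1-yl]methyl benzoate F6. The chloroacetyl group is then removed with thiourea and NaHCO3 in MeOH–THF at 50 °C, which leaves both benzoates in place and gives 9.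

**Further compounds**
F1 | step 3 | racemic (1-hydroxy-2-oxocyclohexa-3,5-dien-1-yl)methyl benzoate | O=C(OC[C@@]1(O)C(=O)C=CC=C1)c1ccccc1.O=C(OC[C@]1(O)C(=O)C=CC=C1)c1ccccc1
F2 | step 3 | racemic [(1R*,6S*)-1,6-dihydroxycyclohexa-2,4-dien-1-yl]methyl benzoate | O=C(OC[C@@]1(O)[C@@H](O)C=CC=C1)c1ccccc1.O=C(OC[C@]1(O)[C@H](O)C=CC=C1)c1ccccc1
F3 | step 3 | racemic [(1R*,6S*)-6-(benzoyloxy)-1-hydroxycyclohexa-2,4-dien-1-yl]methyl benzoate | O=C(OC[C@@]1(O)[C@@H](OC(=O)c2ccccc2)C=CC=C1)c1ccccc1.O=C(OC[C@]1(O)[C@H](OC(=O)c2ccccc2)C=CC=C1)c1ccccc1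
F4 | step 5 | [(1S,2S,5S,6S)-2-(benzoyloxy)-1,5,6-trihydroxycyclohex-3-en-1-yl]methyl benzoate | O=C(OC[C@@]1(O)[C@@H](OC(=O)c2ccccc2)C=C[C@H](O)[C@@H]1O)c1ccccc1
F5 | step 5 | [(1S,2S,6R)-2-(benzoyloxy)-1,6-dihydroxy-5-oxocyclohex-3-en-1-yl]methyl benzoate | O=C(OC[C@@]1(O)[C@@H](OC(=O)c2ccccc2)C=CC(=O)[C@@H]1O)c1ccccc1
F6 | step 6 | [(1S,2S,5R,6S)-2-(benzoyloxy)-5-(chloroacetoxy)-1,6-dihydroxycyclohex-3-en-1-yl]methyl benzoate | O=C(OC[C@@]1(O)[C@@H](OC(=O)c2ccccc2)C=C[C@@H](OC(=O)CCl)[C@@H]1O)c1ccccc1
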